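## Analysis of the target

The target 33 is a cembranoid with a 14-membered carbocycle, numbered here C1 (oxolane CH carrying C15 and its two methyl groups), C2 (oxolane CH2), C3 (oxolane OCH), C4 (CH carrying C18H2O), C5, C6, C7=C8 (C8 carries the formyl carbon C19), C9, C10, C11=C12 (C12 carries the methyl C20), C13 and C14, which returns to C1. An ether oxygen joins C15 to C3, so a 2,2-dimethyloxolane (O, C15, C1, C2, C3) is bridged across the carbocycle. There are three stereocentres, C1 (R), C3 (R) and C4 (R): the two ring arms at C1 and C3 are cis on the oxolane, and C4 carries its C18 arm anti to the C3–O bond when C2–C3–C4–C5 is drawn as a zigzag. Both trisubstituted olefins are cis within the ring, (7E) for the 2-alkyl enal and (11Z) for the methyl-bearing olefin. The sensitive groups are the hydrogen malonate (acyl transfer, decarboxylation on heating), the enal (conjugate addition, geometric isomerisation) and the tertiary alkyl ether (ionisation in strong acid), so C18 is acylated last and C19 reaches the aldehyde level late. The hard points are C1, a tertiary CH between two methylene groups with no neighbouring group to direct it, the closure of a 14-membered ring with two defined trisubstituted olefins, and the different final oxidation levels of C18 and C19. The strategy rests on the segment C14–C1–C2–C3: a CH with one carbon substituent (C15) between C14H2 and C2H2, next to a C3 that can come from an sp2 carbon, is the imprint of a primary alkyl boronate (C14), a vinyl unit (C1, C2) and an alkenyl electrophile (C3), with boron on C1 as placeholder for C15.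

## Retrosynthetic reasoning

**C18–O acyl bond.** The hydrogen malonate of 33 is cut first, leaving hydroxy enal 32. It is the most labile group, and a primary alcohol can be converted into the half ester in one operation that needs no protecting group on the acid.

**Oxidation levels of C18 and C19.** Enal 32 is traced to diol 31, in which C19–OH is allylic and C18–OH is not, so an allylic oxidant tells them apart. Diol 31 comes from aldehyde ester 30 by a single hydride reduction. No carbon–carbon bond is cut here; the gain is that C18 and C19 can travel as an aldehyde and an ester.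

**O–C3 bond of the oxolane.** Cutting O–C3 in 30 gives the monocyclic hydroxy enal 29. The forward reaction is a transannular conjugate addition of the C15 hydroxyl to C3. It has to set C3 and C4 from the existing C1 centre, and C4 stays correctable because it is alpha to the aldehyde. Enal 29 comes from macrocycle 27 through alcohol 28 by unmasking and oxidising C18.

**C8–C9 bond of the carbocycle.** The ring of 27 is opened between the sp2 carbon C8 and the sp3 carbon C9, giving bromo enoate diene 25 (through borane 26). This bond is chosen because a terminal diene can be hydroborated at C9 in the presence of trisubstituted olefins, and the alkenyl bromide fixes the C7=C8 geometry before the ring is closed. The forward reaction has to couple an alkylborane with an alkenyl bromide intramolecularly, with retention.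

**C7=C8 and C9=C10.** Compound 25 is taken back through aldehyde 24, diene acetal 23, enal 22 and allylic alcohol 21 to the doubly protected tertiary alcohol 20. Two carbonyl olefinations add C8 with C19 at one terminus and C9 at the other. The termini C7 (masked aldehyde) and C10 (allylic alcohol) are what a three-component coupling leaves.

**C15–O and C1–C15.** The tertiary alcohol 20 comes from the 1,1-disubstituted olefin 19 by Markovnikov hydration. Olefin 19 comes from secondary boronate 17 by replacing boron with an isopropenyl group. That replacement must be stereoretentive, so that the configuration made at the C–B bond becomes that of C1.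

**C1–C14 and C2–C3 (key disconnection).** Boronate 17 is cut on both sides of the C1–C2 unit into primary boronate 8, vinyllithium 10 and enol triflate 15. Nowhere else can two skeletal bonds and the isolated C1 stereocentre be made at once from fragments of similar size. The forward reaction has to join the three components and choose one face of the vinyl group.

**Fragments.** Boronate 8 is traced through iodide 7 and alcohol 6 to alkenyl iodide 4, from 3 and but-2-yn-1-ol 1. The Z olefin comes from an anti hydroalumination, and C13–C14 from a two-carbon epoxide. Triflate 15 is traced through alcohol 14 and ester triflate 13 to formyl ester 12 and the acetal ester 11. C3 comes from a formate ester, and C7 is already at the aldehyde level. Vinyllithium 10 comes from tetravinyltin 9.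

## Alternatives that were turned down

Alternative 1: The ring is cut at C9–C10 and the C7=C8 olefin is traced to a C7 acetate. In the open-chain precursor A2, C10 is an allylic phenyl sulfone and C8 is the alpha carbon of an acrylate whose methylene is C9. Deprotonation at C10 and SN2′ attack on C9 with loss of acetate from C7 would give macrocyclic enoate A1.
- For it: the ring, the C9–C10 bond and the C7=C8 olefin with C19 at the acid level form in one operation; the sulfonyl carbanion is soft and tolerant; no transition metal is needed. On the ring closure itself it is at least as strong as the chosen route.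
- Against it: A2 must already hold the complete oxolane with C1, C3 and C4, so the stereochemical problem moves into a long linear sequence that the key step does not help. The C10 carbanion is part of an allyl system (alpha against gamma attack, possible erosion of the 11Z geometry). A1 forms as C10 epimers and still needs reductive desulfonylation at a carbon allylic to C11=C12 and close to the new enoate, where either olefin can shift or be reduced.
- In comparison, the chosen route closes the same region at C8–C9 with no activating group to remove and with the C7=C8 geometry fixed beforehand, and it creates C1 by catalysis in a convergent step.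

Alternative 2: The O–C3 bond of the bicyclic ester A3 is cut, giving the 14-membered hydroxy enoate A4. In the forward sense the C15 alkoxide adds across the ring to C3 of the C3=C4–C18 enoate.
- For it: the oxolane and two of the three stereocentres are made in one step under substrate control, and C15–OH needs no protection. The same type of closure is used late in the chosen route (step 22), so on this point the two are equal.
- Against it as the central step: it presupposes A4, a 14-membered ring with three trisubstituted olefins and the C1 centre, and says nothing about how C1 or the ring are made. All stereochemical risk sits in one reversible addition. An ester acceptor is less electrophilic than an enal and needs a stronger base, under which retro-addition competes.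
- In comparison, the chosen strategy keeps this closure with the more reactive enal acceptor but is built around the step that creates C1 enantioselectively and assembles the C7–C10 chain.

Alternative 3: The ring is cut at C12–C13. In precursor A6 a vinyl group (C13=C14) on C1 of a preformed oxolane is hydroborated and the primary borane is coupled intramolecularly with a (Z)-alkenyl iodide at C12, giving macrocycle A5.
- For it: C1 comes from the chiral pool with its C15 substituent, so no enantioselective catalyst is needed, and here it is stronger than the chosen route. The 11Z geometry is locked in the iodide, and a monosubstituted olefin is hydroborated safely next to trisubstituted ones. The ring closure is of the same kind as step 19 of the chosen route and is equally strong.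
- Against it: the chiral-pool ring must be cleaved and rebuilt into the oxolane; C3 and C4 must be set early in an open chain by separate stereocontrolled steps; the whole C3–C12 chain, with the (7E) olefin, C19 and the sensitive alkenyl iodide, is then assembled linearly on that oxolane.
- In comparison, the chosen strategy is convergent: two fragments of four and five steps meet in the step that sets C1, and C3 and C4 are set later by the ring.

Key step: step 11

## Remarks on the chemistry (assumptions)

- The antipode of the MandyPhos ligand, 1,1′-bis[bis(3,5-dimethylphenyl)phosphino]-2,2′-bis[α-(dimethylamino)benzyl]ferrocene, is taken that gives (R) at C1.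
- On the triflate, C18 carries a TBDPS ether, C7 is a dimethyl acetal, and the enol triflate is the single Z isomer; the C3=C4 geometry does not reach the target.

## Route

Step 1
Reactants: 1 but-2-yn-1-ol
Product: 3 (2Z)-3-iodobut-2-en-1-ol, via cyclic alkenylalanate 2 (not isolated)
Conditions: NaAlH2(OCH2CH2OCH3)2, THF, 0 °C to rt; then I2, −78 °C to 0 °C
Reagents that add atoms: iodine, II
Why: The propargylic alkoxide delivers hydride to C2 (anti hydroalumination) and leaves aluminium on C3 in a five-membered alanate; iodinolysis with retention puts iodine cis to CH2OH, the Z geometry that becomes C11=C12 (hydroalumination–iodination of propargylic alcohols).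

Step 2
Reactants: 3 (2Z)-3-iodobut-2-en-1-ol
Product: 4 tert-butyl{[(2Z)-3-iodobut-2-en-1-yl]oxy}dimethylsilane
Conditions: TBSCl, imidazole, CH2Cl2, 0 °C to rt
Reagents that add atoms: tert-butyl(chloro)dimethylsilane, CC(C)(C)[Si](C)(C)Cl
Why: Standard silylation of a primary allylic alcohol; the TBS ether masks C10–OH through the organolithium and palladium steps.

Step 3
Reactants: 4 tert-butyl{[(2Z)-3-iodobut-2-en-1-yl]oxy}dimethylsilane
Product: 6 (3Z)-5-{[tert-butyl(dimethyl)silyl]oxy}-3-methylpent-3-en-1-ol, via alkenyllithium 5 (not isolated)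
Conditions: t-BuLi (2.1 equiv), Et2O, −78 °C; then oxirane, BF3·OEt2, −78 °C
Reagents that add atoms: oxirane (ethylene oxide), C1CO1
Why: Iodine–lithium exchange is stereoretentive at the alkenyl carbon, and the alkenyllithium opens BF3-activated oxirane at −78 °C, where 1,4-migration of the cis silyl group from oxygen to carbon is slow; C13 and C14 arrive cis to C10.

Step 4
Reactants: 6 (3Z)-5-{[tert-butyl(dimethyl)silyl]oxy}-3-methylpent-3-en-1-ol
Product: 7 tert-butyl{[(2Z)-5-iodo-3-methylpent-2-en-1-yl]oxy}dimethylsilane
Conditions: I2, PPh3, imidazole, CH2Cl2, 0 °C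
Reagents that add atoms: iodine, II
Why: Appel-type iodination of the primary homoallylic alcohol under buffered conditions that leave the allylic silyl ether and the Z olefin untouched.

Step 5
Reactants: 7 tert-butyl{[(2Z)-5-iodo-3-methylpent-2-en-1-yl]oxy}dimethylsilane
Product: 8 tert-butyldimethyl{[(2Z)-3-methyl-5-(4,4,5,5-tetramethyl-1,3,2-dioxaborolan-2-yl)pent-2-en-1-yl]oxy}silane (C10–C14 boronate)
Conditions: B2pin2, CuI (10 mol%), PPh3, LiOMe, DMF, rt
Reagents that add atoms: bis(pinacolato)diboron, CC1(C)OB(OC1(C)C)B1OC(C)(C)C(C)(C)O1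
Why: Copper-catalysed borylation of a primary alkyl iodide tolerates the silyl ether and the trisubstituted olefin and avoids a strongly basic organometallic next to the allylic ether.

Step 6
Reactants: 9 tetravinyltin
Product: 10 vinyllithium
Conditions: n-BuLi (4 equiv), pentane, rt; solid washed with pentane, dissolved in Et2O
Reagents that add atoms: n-butyllithium, [Li]CCCC
Why: Tin–lithium exchange gives halide-free vinyllithium; halide ions would occupy the cationic palladium site needed in step 11.

Step 7
Reactants: 11 methyl 5,5-dimethoxypentanoate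
Product: 12 methyl (2Z)-2-(hydroxymethylidene)-5,5-dimethoxypentanoate (enol form of the 2-formyl ester)
Conditions: NaH, HCO2Me, cat. MeOH, Et2O, 0 °C to rt; then AcOH (1 equiv), 0 °C
Reagents that add atoms: methyl formate, COC=O
Why: Crossed Claisen condensation of the ester enolate with methyl formate, driven by formation of the stabilised enolate; the acetal survives the base and the buffered quench, and the new carbon is C3.

Step 8
Reactants: 12 methyl (2Z)-2-(hydroxymethylidene)-5,5-dimethoxypentanoate
Product: 13 methyl (2Z)-5,5-dimethoxy-2-({[(trifluoromethyl)sulfonyl]oxy}methylidene)pentanoate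
Conditions: NaH, Et2O, 0 °C; then Tf2O, −78 °C to 0 °C
Reagents that add atoms: trifluoromethanesulfonic anhydride, O=S(=O)(OS(=O)(=O)C(F)(F)F)C(F)(F)F
Why: The sodium enolate is held as a chelate between the formyl and ester oxygens, so O-sulfonylation should give the enol triflate with OTf cis to the ester (Z); this geometry only serves to give single compounds downstream.

Step 9
Reactants: 13 methyl (2Z)-5,5-dimethoxy-2-({[(trifluoromethyl)sulfonyl]oxy}methylidene)pentanoate
Product: 14 (1Z)-2-(hydroxymethyl)-5,5-dimethoxypent-1-en-1-yl trifluoromethanesulfonate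
Conditions: i-Bu2AlH (2.2 equiv), CH2Cl2, −78 °C
Reagents that add atoms: none
Why: i-Bu2AlH reduces the conjugated ester by 1,2-addition at −78 °C and does not attack the alkenyl triflate or the acetal; the new CH2OH is C18.

Step 10
Reactants: 14 (1Z)-2-(hydroxymethyl)-5,5-dimethoxypent-1-en-1-yl trifluoromethanesulfonate
Product: 15 (1Z)-2-({[tert-butyl(diphenyl)silyl]oxy}methyl)-5,5-dimethoxypent-1-en-1-yl trifluoromethanesulfonate (C3–C7 enol triflate carrying C18)
Conditions: TBDPSCl, imidazole, CH2Cl2, rt
Reagents that add atoms: tert-butyl(chloro)diphenylsilane, CC(C)(C)[Si](Cl)(c1ccccc1)c1ccccc1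
Why: Silylation as the TBDPS ether, which is stable to the acidic methanolysis that later removes the TBS ether at C10.

Step 11
Reactants: 8 C10–C14 pinacol boronate, 10 vinyllithium, 15 C3–C7 enol triflate
Product: 17 (R)-C1 secondary pinacol boronate spanning C7 to C10, via lithium alkyl(vinyl)borate 16 (not isolated)
Conditions: 8 + 10 (1.0 equiv), Et2O, 0 °C to rt; evaporate; then 15 (1.1 equiv), Pd(OAc)2 (2 mol%), MandyPhos bisphosphine (2.4 mol%), THF, 60 °C
Reagents that add atoms: none
Why: Vinyllithium 10 adds to the boron of 8 to give the four-coordinate borate 16; zerovalent palladium, formed from Pd(OAc)2 and the bisphosphine, inserts into the C3–O bond of 15 and, because triflate does not coordinate, gives a cationic alkenyl complex of divalent palladium. This complex binds the vinyl group of 16 and triggers a 1,2-metallate shift in which the primary C14 group migrates from boron to C1 anti to palladium while palladium bonds C2; reductive elimination then forms C2–C3 with retention of the olefin geometry of 15. The closest known reaction type is the palladium-catalysed enantioselective conjunctive cross-coupling of alkyl(vinyl)borates with alkenyl triflates. No ring is closed. The C1 stereocentre is set by the chiral bisphosphine, which selects the enantioface of the bound vinylborate; the ligand antipode is chosen to give (R). The step needs the conjunctive pathway to outrun direct Suzuki-type transfer of the vinyl or alkyl group and beta-hydride elimination from the C2–palladium intermediate; the chelating ligand, the halide-free medium and the high migratory aptitude of an unbranched primary alkyl group should secure this. Both partners carry only silyl ethers, an acetal and isolated trisubstituted olefins, none of which competes for palladium or for the borate.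

Step 12
Reactants: 17 (R)-C1 secondary pinacol boronate
Product: 19 tert-butyl{[(2Z,6R,8Z)-9-({[tert-butyl(diphenyl)silyl]oxy}methyl)-12,12-dimethoxy-3-methyl-6-(prop-1-en-2-yl)dodeca-2,8-dien-1-yl]oxy}dimethylsilane, via lithium isopropenylborate 18 (not isolated)
Conditions: isopropenyllithium (from 2-bromopropene, t-BuLi, Et2O, −78 °C), THF, −78 °C; then I2, THF; NaOMe, MeOH, −78 °C to rt
Reagents that add atoms: 2-bromopropene, CC(Br)=C
Why: Zweifel olefination: isopropenyllithium forms borate 18, iodine activates the alkenyl group, C1 migrates from boron to carbon with retention, and methoxide induces anti elimination of boron and iodide; C15 therefore replaces boron at C1 without loss of configuration.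

Step 13
Reactants: 19 isopropenyl compound
Product: 20 (3R,5Z)-3-[(3Z)-5-{[tert-butyl(dimethyl)silyl]oxy}-3-methylpent-3-en-1-yl]-6-({[tert-butyl(diphenyl)silyl]oxy}methyl)-9,9-dimethoxy-2-methylnon-5-en-2-ol
Conditions: Co(acac)2 (20 mol%), PhSiH3, O2 (1 atm), THF, 0 °C to rt
Reagents that add atoms: dioxygen, O=O
Why: Mukaiyama hydration: a cobalt hydride transfers a hydrogen atom to the terminal CH2 of the 1,1-disubstituted olefin, and the tertiary C15 radical is trapped by O2 and reduced to the alcohol. The two trisubstituted olefins are more hindered and carry deactivating allylic oxygen, so they should react more slowly; C1 is not touched.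

Step 14
Reactants: 20 tertiary alcohol with C10–OTBS
Product: 21 (2Z,6R,8Z)-9-({[tert-butyl(diphenyl)silyl]oxy}methyl)-6-(2-hydroxypropan-2-yl)-12,12-dimethoxy-3-methyldodeca-2,8-dien-1-ol
Conditions: PPTS (0.2 equiv), MeOH, rt
Reagents that add atoms: none
Why: Acid-catalysed methanolysis removes the primary TBS ether, while the TBDPS ether is far more stable to acid and the dimethyl acetal is unchanged in methanol.

Step 15
Reactants: 21 C10 allylic alcohol
Product: 22 (2Z,6R,8Z)-9-({[tert-butyl(diphenyl)silyl]oxy}methyl)-6-(2-hydroxypropan-2-yl)-12,12-dimethoxy-3-methyldodeca-2,8-dienal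
Conditions: MnO2 (activated, excess), CH2Cl2, rt
Reagents that add atoms: none
Why: MnO2 oxidises only the allylic C10 alcohol; under these neutral heterogeneous conditions the Z geometry of the enal is expected to hold if the product is used at once.

Step 16
Reactants: 22 (Z)-C10 enal
Product: 23 (3R,5Z)-6-({[tert-butyl(diphenyl)silyl]oxy}methyl)-9,9-dimethoxy-2-methyl-3-[(3Z)-3-methylhexa-3,5-dien-1-yl]non-5-en-2-ol
Conditions: Ph3PCH3Br, KN(SiMe3)2, THF, 0 °C; then 22, −78 °C to 0 °C
Reagents that add atoms: methyltriphenylphosphonium bromide, C[P+](c1ccccc1)(c1ccccc1)c1ccccc1.[Br-]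
Why: Wittig methylenation of the enal at low temperature is faster than gamma-deprotonation, so the (11Z) geometry is kept and C9 enters as the terminal carbon of a 1,3-diene.

Step 17
Reactants: 23 diene acetal
Product: 24 (4Z,7R)-4-({[tert-butyl(diphenyl)silyl]oxy}methyl)-8-hydroxy-8-methyl-7-[(3Z)-3-methylhexa-3,5-dien-1-yl]non-4-enal
Conditions: PPTS (cat.), acetone/H2O (9:1), 40 °C
Reagents that add atoms: water, O
Why: Mild acid hydrolysis of the dimethyl acetal unmasks the C7 aldehyde; the TBDPS ether, the tertiary alcohol and the diene tolerate PPTS in wet acetone.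

Step 18
Reactants: 24 C7 aldehyde
Product: 25 ethyl (2Z,6Z,9R)-2-bromo-6-({[tert-butyl(diphenyl)silyl]oxy}methyl)-10-hydroxy-10-methyl-9-[(3Z)-3-methylhexa-3,5-dien-1-yl]undeca-2,6-dienoate
Conditions: Ph3P=C(Br)CO2Et, CH2Cl2, rt
Reagents that add atoms: ethyl bromo(triphenyl-λ5-phosphanylidene)acetate, CCOC(=O)C(Br)=P(c1ccccc1)(c1ccccc1)c1ccccc1
Why: The Wittig reaction of the stabilised bromo ylide places the ester trans to the C6 chain, so bromine is cis to C6 (Z); this fixes the C7=C8 geometry of the target once bromine is replaced by C9 with retention.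

Step 19
Reactants: 25 (Z)-bromo enoate diene
Product: 27 macrocyclic ethyl ester: 14-membered ring C1–C14 with (7E)-C7=C8 carrying CO2Et on C8; (11Z)-C11=C12 carrying CH3; (3Z)-C3=C4 carrying CH2OTBDPS; (1R)-C1 carrying C(CH3)2OH, via C9 alkyl-9-BBN borane 26 (not isolated)
Conditions: 9-BBN-H (2.5 equiv), THF, rt; then H2O; slow addition to PdCl2(dppf) (20 mol%), AsPh3, Cs2CO3, DMF/THF/H2O, 50 °C, 2 mM
Reagents that add atoms: none
Why: 9-BBN adds to the terminal CH2 of the 1,3-diene (boron on C9) and leaves the trisubstituted and electron-poor olefins alone. Intramolecular B-alkyl Suzuki–Miyaura coupling with the alkenyl bromide under high dilution then forms C8–C9 with retention and closes the 14-membered ring, a known macrocyclisation mode for alkyl-9-BBN boranes and alkenyl halides, 2-halo enones included.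

Step 20
Reactants: 27 macrocyclic ethyl ester with C18–OTBDPS
Product: 28 macrocyclic diol ester: as 27 with CH2OH (C18) on C4
Conditions: Bu4NF, AcOH, THF, 0 °C to rt
Reagents that add atoms: none
Why: Fluoride cleaves the TBDPS ether; acetic acid buffers the alkoxide so that the ethyl enoate and the tertiary alcohol are not disturbed.

Step 21
Reactants: 28 macrocyclic diol ester
Product: 29 macrocyclic hydroxy enal: as 28 with CHO (C18) on C4; (3Z)-C3=C4
Conditions: MnO2 (activated, excess), CH2Cl2, rt
Reagents that add atoms: none
Why: MnO2 oxidises the allylic C18 alcohol to the 2-alkyl enal, the acceptor for the oxolane closure; the tertiary alcohol is inert.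

Step 22
Reactants: 29 macrocyclic hydroxy enal
Product: 30 oxolane-bridged aldehyde ester: (1R,3R)-oxolane O–C15(CH3)2–C1–C2–C3; C4 carrying CHO with the target's spatial arrangement (4S by rule because CHO outranks C3); (7E)-CO2Et enoate; (11Z) olefin
Conditions: DBU (0.5 equiv), toluene, rt
Reagents that add atoms: none
Why: The C15 alkoxide adds to C3 of the enal in a 5-exo-trig transannular oxa-Michael addition and the enolate is protonated at C4. Addition and C4 protonation are reversible, so the enal geometry is irrelevant and the most stable bridged isomer should result: the two arms of the carbocycle can span the oxolane only cis (C3), and C4 is expected to place the formyl group on the outer face of the ring, anti to the C3–O bond, as in the target.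

Step 23
Reactants: 30 oxolane-bridged aldehyde ester
Product: 31 oxolane-bridged diol: (1R,3R,4R); CH2OH (C18) on C4 and CH2OH (C19) on C8
Conditions: i-Bu2AlH (5 equiv), CH2Cl2, −78 °C to −20 °C
Reagents that add atoms: none
Why: i-Bu2AlH reduces the aldehyde and the conjugated ester to the primary and the allylic alcohol; the hydride is not basic, so C4 is not epimerised and the oxolane does not reopen.

Step 24
Reactants: 31 oxolane-bridged diol
Product: 32 oxolane-bridged hydroxy enal: (1R,3R,4R); CHO (C19) on C8; CH2OH (C18) on C4
Conditions: MnO2 (activated, excess), CH2Cl2, rt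
Reagents that add atoms: none
Why: MnO2 distinguishes the two primary alcohols: only the allylic C19 alcohol is oxidised, giving the (7E) enal and leaving C18–OH free.

Step 25
Reactants: 32 oxolane-bridged hydroxy enal
Product: 33 target CNP0170412.1 (C18 hydrogen malonate)
Conditions: Meldrum's acid (1.2 equiv), toluene, 90 °C
Reagents that add atoms: 2,2-dimethyl-1,3-dioxane-4,6-dione (Meldrum's acid), CC1(C)OC(=O)CC(=O)O1
Why: The primary alcohol opens Meldrum's acid on heating with loss of acetone and gives the hydrogen malonate directly, without base, coupling agent or protecting group; without an amine catalyst the hindered 2-alkyl enal should not undergo Knoevenagel condensation.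

## Compound list

1 | but-2-yn-1-ol | CC#CCO | starting material
2 | sodium 2,2-bis(2-methoxyethoxy)-3-methyl-2,5-dihydro-1,2-oxaaluminol-2-uide (cyclic alkenylalanate) | [Na+].CC1=CCO[Al-]1(OCCOC)OCCOC | intermediate
3 | (2Z)-3-iodobut-2-en-1-ol | C/C(I)=C/CO | intermediate
4 | tert-butyl{[(2Z)-3-iodobut-2-en-1-yl]oxy}dimethylsilane | C/C(I)=C/CO[Si](C)(C)C(C)(C)C | intermediate
5 | [(2E)-4-{[tert-butyl(dimethyl)silyl]oxy}but-2-en-2-yl]lithium (lithium cis to the silyloxymethyl group) | C/C([Li])=C/CO[Si](C)(C)C(C)(C)C | intermediate
6 | (3Z)-5-{[tert-butyl(dimethyl)silyl]oxy}-3-methylpent-3-en-1-ol | C/C(CCO)=C/CO[Si](C)(C)C(C)(C)C | intermediate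
7 | tert-butyl{[(2Z)-5-iodo-3-methylpent-2-en-1-yl]oxy}dimethylsilane | C/C(CCI)=C/CO[Si](C)(C)C(C)(C)C | intermediate
8 | tert-butyldimethyl{[(2Z)-3-methyl-5-(4,4,5,5-tetramethyl-1,3,2-dioxaborolan-2-yl)pent-2-en-1-yl]oxy}silane (C10–C14 boronate) | CC1(C)OB(CC/C(C)=C\CO[Si](C)(C)C(C)(C)C)OC1(C)C | intermediate
9 | tetraethenylstannane (tetravinyltin) | C=C[Sn](C=C)(C=C)C=C | starting material
10 | ethenyllithium (vinyllithium; C1 and C2) | [Li]C=C | intermediate
11 | methyl 5,5-dimethoxypentanoate | COC(=O)CCCC(OC)OC | starting material
12 | methyl (2Z)-2-(hydroxymethylidene)-5,5-dimethoxypentanoate (enol form of the 2-formyl ester) | COC(=O)/C(=C\O)CCC(OC)OC | intermediate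
13 | methyl (2Z)-5,5-dimethoxy-2-({[(trifluoromethyl)sulfonyl]oxy}methylidene)pentanoate | COC(=O)/C(=C\OS(=O)(=O)C(F)(F)F)CCC(OC)OC | intermediate
14 | (1Z)-2-(hydroxymethyl)-5,5-dimethoxypent-1-en-1-yl trifluoromethanesulfonate | OC/C(=C\OS(=O)(=O)C(F)(F)F)CCC(OC)OC | intermediate
15 | (1Z)-2-({[tert-butyl(diphenyl)silyl]oxy}methyl)-5,5-dimethoxypent-1-en-1-yl trifluoromethanesulfonate (C3–C7 enol triflate carrying C18) | CC(C)(C)[Si](c1ccccc1)(c1ccccc1)OC/C(=C\OS(=O)(=O)C(F)(F)F)CCC(OC)OC | intermediate
16 | lithium [(3Z)-5-{[tert-butyl(dimethyl)silyl]oxy}-3-methylpent-3-en-1-yl](ethenyl)(2,3-dimethylbutane-2,3-diolato)borate | [Li+].C=C[B-]1(CC/C(C)=C\CO[Si](C)(C)C(C)(C)C)OC(C)(C)C(C)(C)O1 | intermediate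
17 | 2-[(2Z,6R,8Z)-1-{[tert-butyl(dimethyl)silyl]oxy}-9-({[tert-butyl(diphenyl)silyl]oxy}methyl)-12,12-dimethoxy-3-methyldodeca-2,8-dien-6-yl]-4,4,5,5-tetramethyl-1,3,2-dioxaborolane ((R)-C1 boronate spanning C7 to C10) | CC1(C)OB(OC1(C)C)[C@@H](C/C=C(\CO[Si](c2ccccc2)(c2ccccc2)C(C)(C)C)CCC(OC)OC)CC/C(C)=C\CO[Si](C)(C)C(C)(C)C | intermediate
18 | lithium borate of 17 carrying prop-1-en-2-yl on boron (C1 unchanged) | [Li+].C=C(C)[B-]1(OC(C)(C)C(C)(C)O1)[C@@H](C/C=C(\CO[Si](c2ccccc2)(c2ccccc2)C(C)(C)C)CCC(OC)OC)CC/C(C)=C\CO[Si](C)(C)C(C)(C)C | intermediate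
19 | tert-butyl{[(2Z,6R,8Z)-9-({[tert-butyl(diphenyl)silyl]oxy}methyl)-12,12-dimethoxy-3-methyl-6-(prop-1-en-2-yl)dodeca-2,8-dien-1-yl]oxy}dimethylsilane | C=C(C)[C@@H](C/C=C(\CO[Si](c1ccccc1)(c1ccccc1)C(C)(C)C)CCC(OC)OC)CC/C(C)=C\CO[Si](C)(C)C(C)(C)C | intermediate
20 | (3R,5Z)-3-[(3Z)-5-{[tert-butyl(dimethyl)silyl]oxy}-3-methylpent-3-en-1-yl]-6-({[tert-butyl(diphenyl)silyl]oxy}methyl)-9,9-dimethoxy-2-methylnon-5-en-2-ol | CC(C)(O)[C@@H](C/C=C(\CO[Si](c1ccccc1)(c1ccccc1)C(C)(C)C)CCC(OC)OC)CC/C(C)=C\CO[Si](C)(C)C(C)(C)C | intermediate
21 | (2Z,6R,8Z)-9-({[tert-butyl(diphenyl)silyl]oxy}methyl)-6-(2-hydroxypropan-2-yl)-12,12-dimethoxy-3-methyldodeca-2,8-dien-1-ol | CC(C)(O)[C@@H](C/C=C(\CO[Si](c1ccccc1)(c1ccccc1)C(C)(C)C)CCC(OC)OC)CC/C(C)=C\CO | intermediate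
22 | (2Z,6R,8Z)-9-({[tert-butyl(diphenyl)silyl]oxy}methyl)-6-(2-hydroxypropan-2-yl)-12,12-dimethoxy-3-methyldodeca-2,8-dienal | CC(C)(O)[C@@H](C/C=C(\CO[Si](c1ccccc1)(c1ccccc1)C(C)(C)C)CCC(OC)OC)CC/C(C)=C\C=O | intermediate
23 | (3R,5Z)-6-({[tert-butyl(diphenyl)silyl]oxy}methyl)-9,9-dimethoxy-2-methyl-3-[(3Z)-3-methylhexa-3,5-dien-1-yl]non-5-en-2-ol | CC(C)(O)[C@@H](C/C=C(\CO[Si](c1ccccc1)(c1ccccc1)C(C)(C)C)CCC(OC)OC)CC/C(C)=C\C=C | intermediate
24 | (4Z,7R)-4-({[tert-butyl(diphenyl)silyl]oxy}methyl)-8-hydroxy-8-methyl-7-[(3Z)-3-methylhexa-3,5-dien-1-yl]non-4-enal | CC(C)(O)[C@@H](C/C=C(\CO[Si](c1ccccc1)(c1ccccc1)C(C)(C)C)CCC=O)CC/C(C)=C\C=C | intermediate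
25 | ethyl (2Z,6Z,9R)-2-bromo-6-({[tert-butyl(diphenyl)silyl]oxy}methyl)-10-hydroxy-10-methyl-9-[(3Z)-3-methylhexa-3,5-dien-1-yl]undeca-2,6-dienoate | CC(C)(O)[C@@H](C/C=C(\CO[Si](c1ccccc1)(c1ccccc1)C(C)(C)C)CC/C=C(\Br)C(=O)OCC)CC/C(C)=C\C=C | intermediate
26 | C9 alkyl-9-BBN borane from 25 (9-borabicyclo[3.3.1]nonan-9-yl on C9; C9–C10 saturated) | CC(C)(O)[C@@H](C/C=C(\CO[Si](c1ccccc1)(c1ccccc1)C(C)(C)C)CC/C=C(\Br)C(=O)OCC)CC/C(C)=C\CCB1C2CCCC1CCC2 | intermediate
27 | macrocyclic ethyl ester: 14-membered ring C1–C14; (1R)-C1 carrying C(CH3)2OH; (3Z)-C3=C4 with CH2OTBDPS on C4; (7E)-C7=C8 with CO2Et on C8; (11Z)-C11=C12 with CH3 on C12 | CC(C)(O)[C@H]1C/C=C(\CO[Si](c2ccccc2)(c2ccccc2)C(C)(C)C)CC/C=C(/C(=O)OCC)CC/C=C(/C)CC1 | intermediate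
28 | macrocyclic diol ester: as 27 with CH2OH (C18) on C4 | CC(C)(O)[C@H]1C/C=C(\CO)CC/C=C(/C(=O)OCC)CC/C=C(/C)CC1 | intermediate
29 | macrocyclic hydroxy enal: as 28 with CHO (C18) on C4, (3Z) | CC(C)(O)[C@H]1C/C=C(\C=O)CC/C=C(/C(=O)OCC)CC/C=C(/C)CC1 | intermediate
30 | oxolane-bridged aldehyde ester: (1R,3R)-oxolane; C4 carrying CHO (4S by rule, target arrangement); (7E)-CO2Et enoate; (11Z) olefin | C/C1=C/CC/C(C(=O)OCC)=C\CC[C@H](C=O)[C@H]2C[C@@H](CC1)C(C)(C)O2 | intermediate
31 | oxolane-bridged diol: (1R,3R,4R); CH2OH on C4 (C18) and on C8 (C19); (7E,11Z) | C/C1=C/CC/C(CO)=C\CC[C@H](CO)[C@H]2C[C@@H](CC1)C(C)(C)O2 | intermediate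
32 | oxolane-bridged hydroxy enal: (1R,3R,4R); CHO (C19) on C8; CH2OH (C18) on C4; (7E,11Z) | C/C1=C/CC/C(C=O)=C\CC[C@H](CO)[C@H]2C[C@@H](CC1)C(C)(C)O2 | intermediate
33 | CNP0170412.1: (1R,3R,4R,7E,11Z) oxolane-bridged cembranoid enal, C18 hydrogen malonate | C/C1=C/CC/C(C=O)=C\CC[C@H](COC(=O)CC(=O)O)[C@H]2C[C@@H](CC1)C(C)(C)O2 | target

## Step count and least certain steps

Total: 25 steps. Longest linear sequence: 20 steps (steps 1–5, 11, 12–25). The triflate arm takes 4 steps (7–10) and the vinyllithium 1 step (6).

**Step 11 (key step).** The most likely failure is a slow or poorly face-selective metallate shift. The alkenyl triflate is trisubstituted and has a silyloxymethyl group cis to palladium, and crowding at the metal lets direct Suzuki-type transfer of the vinyl group or beta-hydride elimination compete. Fallback (reagent-controlled lithiation–borylation in place of catalysis), setting out from 15 and 8 and returning at 17: Suzuki coupling of 15 with vinylboronic acid pinacol ester (PdCl2(dppf), K3PO4) gives tert-butyl{[(2Z)-2-(3,3-dimethoxypropyl)penta-2,4-dien-1-yl]oxy}diphenylsilane F1. Hydroboration of its terminal olefin with 9-BBN and oxidation with NaBO3 gives (3Z)-4-({[tert-butyl(diphenyl)silyl]oxy}methyl)-7,7-dimethoxyhept-3-en-1-ol F2. N,N-Diisopropylcarbamoyl chloride and Et3N convert it into the carbamate F3. Deprotonation of F3 with s-BuLi and the appropriate sparteine antipode at −78 °C, addition of boronate 8 and warming give 17 by 1,2-shift of C14 with loss of the carbamate.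

**Step 22.** The oxa-Michael equilibrium may lie on the side of the open enal, or equilibration may favour the C4 epimer, because both the addition and the C4 protonation are reversible and no reagent controls them. Fallback (irreversible etherification, then hydroboration), setting out from 28 and returning at 31: ClCO2Me and pyridine give the primary allylic methyl carbonate F10. Pd(PPh3)4 ionises it to the C3–C4–C18 allyl complex, which the C15 alkoxide attacks at C3 (5-exo) to give the oxolane with an exocyclic C4=C18 methylene F11. Hydroboration–oxidation of this 1,1-disubstituted olefin gives the hydroxy ester F12; the uncatalysed (9-BBN) and the rhodium-catalysed (catecholborane, RhCl(PPh3)3) variants have opposite facial preference next to an allylic C–O bond, and the one that gives (4R) is used. Reduction of F12 with i-Bu2AlH as in step 23 gives 31.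

**Step 19.** Intermolecular coupling, protodeboronation or beta-hydride elimination of the alkylpalladium intermediate may outrun ring closure, since the 14-membered transition state is entropically costly. Fallback (olefination ring closure at C7=C8), setting out from 23 and returning at 27: 9-BBN then NaBO3 give the C9 alcohol F6; I2, PPh3 and imidazole give the iodide F7; the sodium salt of triethyl phosphonoacetate (NaH, DMF) is alkylated to the phosphonate F8; PPTS in wet acetone unmasks the aldehyde F9; an intramolecular Horner–Wadsworth–Emmons reaction (LiCl, DBU, MeCN, high dilution) gives 27 with the ester trans to C6.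

**Step 13.** Chemoselectivity may be lost through hydrogen-atom transfer to the two trisubstituted olefins, which also give tertiary radicals. Fallback (carbonyl addition in place of olefin hydration), setting out from 17 and returning at 20: Zweifel olefination of 17 with 1-ethoxyvinyllithium (from ethyl vinyl ether and t-BuLi; then I2, NaOMe) gives the enol ether F4. Dilute aqueous oxalic acid in THF at 0 °C hydrolyses this 2-alkoxyalkene far faster than the dimethyl acetal and gives the methyl ketone F5. MeMgBr with CeCl3 at −78 °C adds to the ketone to give 20; the adduct cannot epimerise at C1.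

**Step 25.** Knoevenagel condensation of Meldrum's acid at the enal, or decarboxylation of the half ester at 90 °C, may compete with acylation. Fallback (protected half ester, neutral deprotection), setting out from 32 and returning at 33: acylation with allyl hydrogen malonate (EDC hydrochloride, DMAP, CH2Cl2, 0 °C) gives the allyl malonate diester F13. Pd(PPh3)4 with sodium 2-ethylhexanoate transfers the allyl group to the carboxylate scavenger at rt, and acidification gives 33; no amine or hydride touches the enal.

## Further compounds

F1 | step 11 | tert-butyl{[(2Z)-2-(3,3-dimethoxypropyl)penta-2,4-dien-1-yl]oxy}diphenylsilane | C=C/C=C(\CO[Si](c1ccccc1)(c1ccccc1)C(C)(C)C)CCC(OC)OC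
F2 | step 11 | (3Z)-4-({[tert-butyl(diphenyl)silyl]oxy}methyl)-7,7-dimethoxyhept-3-en-1-ol | OCC/C=C(\CO[Si](c1ccccc1)(c1ccccc1)C(C)(C)C)CCC(OC)OC
F3 | step 11 | (3Z)-4-({[tert-butyl(diphenyl)silyl]oxy}methyl)-7,7-dimethoxyhept-3-en-1-yl N,N-di(propan-2-yl)carbamate | CC(C)N(C(C)C)C(=O)OCC/C=C(\CO[Si](c1ccccc1)(c1ccccc1)C(C)(C)C)CCC(OC)OC
F4 | step 13 | 1-ethoxyvinyl analogue of 19 (C1 carrying 1-ethoxyethenyl, R) | C=C(OCC)[C@@H](C/C=C(\CO[Si](c1ccccc1)(c1ccccc1)C(C)(C)C)CCC(OC)OC)CC/C(C)=C\CO[Si](C)(C)C(C)(C)C
F5 | step 13 | methyl ketone (C1 carrying acetyl, configuration as in 19) | CC(=O)[C@@H](C/C=C(\CO[Si](c1ccccc1)(c1ccccc1)C(C)(C)C)CCC(OC)OC)CC/C(C)=C\CO[Si](C)(C)C(C)(C)C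
F6 | step 19 | C9 primary alcohol from hydroboration–oxidation of 23 | CC(C)(O)[C@@H](C/C=C(\CO[Si](c1ccccc1)(c1ccccc1)C(C)(C)C)CCC(OC)OC)CC/C(C)=C\CCO
F7 | step 19 | C9 primary iodide | CC(C)(O)[C@@H](C/C=C(\CO[Si](c1ccccc1)(c1ccccc1)C(C)(C)C)CCC(OC)OC)CC/C(C)=C\CCI
F8 | step 19 | C8 phosphonoacetate (ethyl ester and diethyl phosphonate on C8; C7 dimethyl acetal) | CC(C)(O)[C@@H](C/C=C(\CO[Si](c1ccccc1)(c1ccccc1)C(C)(C)C)CCC(OC)OC)CC/C(C)=C\CCC(C(=O)OCC)P(=O)(OCC)OCC
F9 | step 19 | C7 aldehyde C8 phosphonoacetate | CC(C)(O)[C@@H](C/C=C(\CO[Si](c1ccccc1)(c1ccccc1)C(C)(C)C)CCC=O)CC/C(C)=C\CCC(C(=O)OCC)P(=O)(OCC)OCC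
F10 | step 22 | C18 methyl carbonate of 28 | CC(C)(O)[C@H]1C/C=C(\COC(=O)OC)CC/C=C(/C(=O)OCC)CC/C=C(/C)CC1
F11 | step 22 | oxolane-bridged ester with exocyclic C4=C18 methylene | C/C1=C/CC/C(C(=O)OCC)=C\CCC(=C)[C@H]2C[C@@H](CC1)C(C)(C)O2
F12 | step 22 | oxolane-bridged C18 alcohol C19 ethyl ester (1R,3R,4R) | C/C1=C/CC/C(C(=O)OCC)=C\CC[C@H](CO)[C@H]2C[C@@H](CC1)C(C)(C)O2
F13 | step 25 | allyl malonate diester of 32 | C/C1=C/CC/C(C=O)=C\CC[C@H](COC(=O)CC(=O)OCC=C)[C@H]2C[C@@H](CC1)C(C)(C)O2
A1 | alternative 1 | macrocyclic methyl C19 enoate with phenylsulfonyl at C10 (C10 epimers) | COC(=O)/C1=C/CC[C@H](CO[Si](C)(C)C(C)(C)C)[C@H]2C[C@@H](CC/C(C)=C\C(C1)S(=O)(=O)c3ccccc3)C(C)(C)O2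
A2 | alternative 1 | open-chain 2-(1-acetoxyalkyl)acrylate with C10 allylic phenyl sulfone | COC(=O)C(=C)C(OC(C)=O)CC[C@H](CO[Si](C)(C)C(C)(C)C)[C@H]1C[C@@H](CC/C(C)=C\CS(=O)(=O)c2ccccc2)C(C)(C)O1
A3 | alternative 2 | oxolane-bridged macrocyclic C18 methyl ester | C/C1=C/CC/C(CO[Si](C)(C)C(C)(C)C)=C\CC[C@H](C(=O)OC)[C@H]2C[C@@H](CC1)C(C)(C)O2
A4 | alternative 2 | 14-membered C15 hydroxy C3=C4–C18 enoate | C/C1=C/CC/C(CO[Si](C)(C)C(C)(C)C)=C\CC/C(C(=O)OC)=C\C[C@@H](CC1)C(C)(C)O
A5 | alternative 3 | protected oxolane-bridged macrocycle with both ring-cis olefins | C/C1=C/CC/C(COCc3ccc(OC)cc3)=C\CC[C@H](CO[Si](C)(C)C(C)(C)C)[C@H]2C[C@@H](CC1)C(C)(C)O2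
A6 | alternative 3 | open-chain (Z)-C12 alkenyl iodide with C13=C14 vinyl group on C1 of the oxolane | C/C(I)=C/CC/C(COCc1ccc(OC)cc1)=C\CC[C@H](CO[Si](C)(C)C(C)(C)C)[C@H]2C[C@@H](C=C)C(C)(C)O2
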